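The constant for turnover of substrate by free catalyst is 4350 times larger than the constant for activation of precatalyst by coupling partner.

    substrate + free catalyst → free catalyst + open intermediate (k1 = 27 L mol⁻¹ min⁻¹)
    coupling partner + catalyst intermediate → second catalyst + target (k2 = 13 L mol⁻¹ min⁻¹)
    coupling partner + precatalyst → free catalyst + spent reagent (k3 = 0.0062 L mol⁻¹ min⁻¹)
    second catalyst + open intermediate ⇌ catalyst intermediate (K4 = 3.2 L mol⁻¹, k4 = 21 L mol⁻¹ min⁻¹)

substrate 1.0 M; coupling partner 0.700 M; second catalyst 0.58 mM; precatalyst 100 mM

- the form that holds most of the catalyst when 10 % of the substrate are converted (precatalyst / free catalyst)
- its share of the catalyst then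

Where does the catalyst start? As precatalyst, with no free catalyst, so substrate waits for activation.

How fast does precatalyst open? Call the activation rate the pseudo-first-order constant 0.00434 min⁻¹, the fraction of the precatalyst opened per minute with coupling partner as charged. For a longer stretch I multiply it by the mean fraction of coupling partner left, and the share opened by a time is one minus the exponential of minus rate times time.

When is 10 % of the substrate gone? Early on, free catalyst grows in proportion to time. The logarithm of the substrate's fall, 0.105, therefore equals half the product of the turnover constant, the precatalyst charge, the activation rate and the time squared. That gives 4.24 min, and by then 1.84 % of the catalyst is free, leaving 98.2 % as precatalyst.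

But you held coupling partner at its charge. Yes. Even with the second catalyst fully bound, the second cycle takes coupling partner at a fractional rate of 0.00754 min⁻¹, or 3.20 % of it by that time. The mean is then lower by at most 1.60 %. A lower activation rate also lengthens the time to the mark, so my share goes with the square root of that rate and drops by at most 0.015 percentage points.

The forecast names precatalyst at 98.2 %, holding that “the second catalytic cycle consumes too little coupling partner to change this”.

The simulation gives precatalyst at 98.2 %, with free catalyst at 1.83 %, after 4.26 min.

After 0.300 h this flask has substrate down to 16.0 %, with precatalyst, which stays outside the working round, still at 92.6 % of the catalyst, while the second catalyst passes open intermediate on to target, which stands at 2.72 %. Up to 3.00 h, coupling partner falls to 44.2 %, a mean of its two ends of 72.1 %, and the activation rate at that mean gives 43.1 % of the catalyst opened, where the flask shows 41.9 % free catalyst. After 30.0 h, coupling partner stands at 0.0395 %, target at 63.8 % and precatalyst at 37.8 %.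

Its constants are invented; the flask was simulated.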